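Eunicellane numbering is used in this overview: C1/C10 ring fusion, C2 and C9 ether carbons, C3 (Me, lactone O), C6=C7, C11 (Me, butanoate), C14–C15(Me)–C16(=O). Late disconnections: the seven-membered lactone C16(=O)–O–C3 (Yamaguchi); C16 from a C15 methyl ketone (methylenation, hydroboration, oxidation); the oxonene at C6=C7 (ring-closing metathesis); C11–CH3 (Grignard addition to a C11 ketone, alkoxide butanoylated in the flask); C9–C8 (Sakurai methallylation of a lactol acetate).
Key disconnection: C1–C10 together with C13–C14, by a silyl triflate-promoted intramolecular double Michael reaction (formal Diels–Alder) of a Nazarov-type β-keto ester onto an (E)-enone. It gives a cis-fused γ-lactone/cyclohexene in which the future ether oxygen is still an ester oxygen and C9 is still a carbonyl.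
Enabling feature: C1–C10 is the bond shared by the tetrahydrofuran ring (O, C2, C1, C10, C9) and the cyclohexane ring (C1, C10, C11–C14). C10 lies between the two oxygen-bearing carbons C9 and C11, so at the C9 carboxyl/C11 ketone level it is the nucleophilic α-carbon of a β-keto ester tethered through oxygen to C2, while C1 is the β-carbon of the C1=C14–C15=O enone.
The acyclic precursor comes from nerol: Sharpless epoxidation sets C2/C3, oxidation–Wittig adds C14, C15 and C17, epoxide hydrolysis with inversion at C3 gives the diol, and an acyl Meldrum's acid delivers C9–C13.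
Ring order: γ-lactone (future tetrahydrofuran) and cyclohexane together in the key step, then the nine-membered oxonene, last the seven-membered lactone.

Key step: step 6

Remark: atoms are numbered as in the eunicellane skeleton (bicyclo[8.4.0]tetradecane numbering C1–C14, C15–C17 for the propanoate unit on C14, C18–C20 for the methyl groups on C3, C7 and C11); in this numbering the target is taken as (1S,2S,3S,6Z,9S,10R,11R,14R,15R).

Step 1
Reactants: 1 nerol ((2Z)-3,7-dimethylocta-2,6-dien-1-ol)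
Product: 2 (2S,3R)-2,3-epoxynerol ([(2S,3R)-3-methyl-3-(4-methylpent-3-en-1-yl)oxiran-2-yl]methanol)
Conditions: Ti(OiPr)4 (cat.), L-(+)-diethyl tartrate (cat.), tBuOOH, 4 Å molecular sieves, CH2Cl2, −20 °C
Reagents that add atoms: tert-butyl hydroperoxide, CC(C)(C)OO
Why: Sharpless asymmetric epoxidation, in which the titanium tartrate complex binds the allylic alcohol and delivers oxygen to one face of the (Z)-olefin only, so that C2 (S) and C3 (R) are set together by the L-(+)-tartrate while the remote trisubstituted olefin, which has no directing hydroxyl, should stay untouched.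

Step 2
Reactants: 2 (2S,3R)-2,3-epoxynerol
Product: 4 (3E)-4-[(2S,3R)-3-methyl-3-(4-methylpent-3-en-1-yl)oxiran-2-yl]but-3-en-2-one, via epoxy aldehyde 3 (not isolated)
Conditions: TEMPO (cat.), PhI(OAc)2, CH2Cl2, rt; then Ph3P=CHC(O)CH3, rt
Reagents that add atoms: 1-(triphenylphosphoranylidene)propan-2-one, CC(=O)C=P(c1ccccc1)(c1ccccc1)c1ccccc1
Why: Oxoammonium (TEMPO) oxidation of the primary alcohol to the epoxy aldehyde followed in the same flask by a Wittig reaction with the stabilised acetyl ylide, which should give the (E)-enone and does not touch the two epoxide stereocenters.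

Step 3
Reactants: 4 (3E)-4-[(2S,3R)-3-methyl-3-(4-methylpent-3-en-1-yl)oxiran-2-yl]but-3-en-2-one
Product: 5 (3E,5S,6S)-5,6-dihydroxy-6,10-dimethylundeca-3,9-dien-2-one
Conditions: HClO4 (cat.), THF/H2O 3:1, 0 °C
Reagents that add atoms: water, O
Why: Acid-catalysed hydrolytic epoxide opening in which water attacks the protonated epoxide at the tertiary carbon (the other carbon is deactivated by the adjacent enone) with inversion, so that the cis-epoxide should give the (5S,6S)-diol with the secondary C–O bond retained.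

Step 4
Reactants: 6 Meldrum's acid (2,2-dimethyl-1,3-dioxane-4,6-dione); 7 3-chloropropanoyl chloride
Product: 8 5-(3-chloro-1-hydroxypropylidene)-2,2-dimethyl-1,3-dioxane-4,6-dione
Conditions: pyridine, CH2Cl2, 0 °C → rt
Reagents that add atoms: 3-chloropropanoyl chloride (7), ClCCC(Cl)=O
Why: C-Acylation of Meldrum's acid by the acid chloride gives the enolised acyl Meldrum's acid, a storable acylketene precursor that carries the vinyl ketone of the Nazarov unit masked as a β-chloro ketone; no stereocenter is formed.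

Step 5
Reactants: 5 (3E,5S,6S)-5,6-dihydroxy-6,10-dimethylundeca-3,9-dien-2-one; 8 5-(3-chloro-1-hydroxypropylidene)-2,2-dimethyl-1,3-dioxane-4,6-dione
Product: 9 (3E,5S,6S)-6-hydroxy-6,10-dimethyl-2-oxoundeca-3,9-dien-5-yl 5-chloro-3-oxopentanoate
Conditions: toluene, 80 °C
Reagents that add atoms: acyl Meldrum's acid 8, CC1(C)OC(=O)C(=C(O)CCCl)C(=O)O1
Why: Thermolysis of the acyl Meldrum's acid releases acetone and CO2 to give an acylketene that should be trapped by the secondary allylic hydroxyl in preference to the more hindered tertiary one (acylketene acylation), which places the β-keto ester on the oxygen of C2 without touching a stereocenter.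

Step 6
Reactants: 9 (3E,5S,6S)-6-hydroxy-6,10-dimethyl-2-oxoundeca-3,9-dien-5-yl 5-chloro-3-oxopentanoate
Product: 12 (3S,3aS,4R,7aS)-4-acetyl-7-[(tert-butyldimethylsilyl)oxy]-3-[(2S)-2-[(tert-butyldimethylsilyl)oxy]-6-methylhept-5-en-2-yl]-3a,4,5,7a-tetrahydro-2-benzofuran-1(3H)-one, via Nazarov ester 10 (not isolated), via silyloxy diene 11 (not isolated)
Conditions: Et3N, CH2Cl2, 0 °C; then TBSOTf (2.2 equiv), −78 → −20 °C
Reagents that add atoms: tert-butyldimethylsilyl trifluoromethanesulfonate, CC(C)(C)[Si](C)(C)OS(=O)(=O)C(F)(F)F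
Why: Et3N eliminates HCl (E1cB) to give the vinyl β-keto ester 10, and TBSOTf/Et3N then silylates the tertiary hydroxyl and turns the β-keto ester into the 2-silyloxy diene 11 (C10=C11(OSi)–C12=C13), which adds to the silyl triflate-activated (E)-enone by a Mukaiyama–Michael/Michael sequence (formal intramolecular Diels–Alder reaction) that forms C1–C10 and then C13–C14 and leaves C11 as a regiodefined C11=C12 silyl enol ether. The closest known reaction types are the silyl triflate/amine-promoted intramolecular double Michael reaction and the base-mediated double Michael annulation of Nazarov reagents with enones. The γ-lactone (O, C9, C10, C1, C2) closes by 5-exo-trig attack of C10 on C1, and the cyclohexene (C1, C10, C11–C14) closes by 6-endo-trig attack of the C14 silyl enol ether on C13 of the O-silylated vinyl ketone. C1 is controlled by the existing C2 stereocenter (C10 adds anti to the bulky quaternary C3 substituent with the C2–H eclipsing the enone, which gives the 4,5-trans lactone); C10 lies between the lactone carbonyl and the activated C11 carbonyl and stays configurationally labile until the second bond forms, so both C10 epimers and both enol ether geometries of 11 should funnel into the less strained cis-fused closure; C14 follows from the (E)-enone geometry and the pseudo-equatorial position of the enol ether in the chair-like closure and, being α to the ketone, can still relax to the equatorial acetyl. The step needs silylation of the acidic β-keto ester but not of the methyl ketone of the acceptor, and attack at C1 rather than at the carbonyl; the large acidity difference, the limited amount of TBSOTf, the low temperature and the 5-exo geometry should secure this.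

Step 7
Reactants: 12 (3S,3aS,4R,7aS)-4-acetyl-7-[(tert-butyldimethylsilyl)oxy]-3-[(2S)-2-[(tert-butyldimethylsilyl)oxy]-6-methylhept-5-en-2-yl]-3a,4,5,7a-tetrahydro-2-benzofuran-1(3H)-one
Product: 13 (3S,3aS,4R,7aS)-7-[(tert-butyldimethylsilyl)oxy]-3-[(2S)-2-[(tert-butyldimethylsilyl)oxy]-6-methylhept-5-en-2-yl]-4-(prop-1-en-2-yl)-3a,4,5,7a-tetrahydro-2-benzofuran-1(3H)-one
Conditions: Ph3PCH3Br, KN(SiMe3)2, THF, −78 → 0 °C
Reagents that add atoms: methyltriphenylphosphonium bromide, C[P+](c1ccccc1)(c1ccccc1)c1ccccc1.[Br-]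
Why: Wittig methylenation with the non-stabilised ylide should convert the methyl ketone into the isopropenyl group in preference to the lactone and the silyl enol ether at low temperature; no new stereocenter is formed and C14, if enolised by the basic ylide, should return to the equatorial configuration.

Step 8
Reactants: 13 (3S,3aS,4R,7aS)-7-[(tert-butyldimethylsilyl)oxy]-3-[(2S)-2-[(tert-butyldimethylsilyl)oxy]-6-methylhept-5-en-2-yl]-4-(prop-1-en-2-yl)-3a,4,5,7a-tetrahydro-2-benzofuran-1(3H)-one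
Product: 15 (3S,3aS,4R,7aS)-7-[(tert-butyldimethylsilyl)oxy]-3-[(2S)-2-[(tert-butyldimethylsilyl)oxy]-6-methylhept-5-en-2-yl]-4-(prop-1-en-2-yl)-1,3,3a,4,5,7a-hexahydro-2-benzofuran-1-yl acetate (anomeric mixture), via lactol 14 (not isolated)
Conditions: iBu2AlH, CH2Cl2, −78 °C; then pyridine, DMAP, Ac2O, −78 → 0 °C
Reagents that add atoms: acetic anhydride, CC(=O)OC(C)=O
Why: Low-temperature iBu2AlH reduction stops at the aluminium lactol alkoxide, which is acetylated in the same flask (one-pot reductive acetylation of a lactone) to give the lactol acetate as an anomeric mixture whose two anomers converge on the same oxocarbenium ion in step 9, so the configuration at C9 is immaterial here.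

Step 9
Reactants: 15 lactol acetate (anomeric mixture)
Product: 17 (1S,3S,3aR,7R,7aS)-1-[(2S)-2-[(tert-butyldimethylsilyl)oxy]-6-methylhept-5-en-2-yl]-3-(2-methylprop-2-en-1-yl)-7-(prop-1-en-2-yl)hexahydro-2-benzofuran-4(1H)-one, via methallylated silyl enol ether 16 (not isolated)
Conditions: trimethyl(2-methylallyl)silane (excess), BF3·OEt2, CH2Cl2, −78 °C; then 1 M HCl, THF, 0 °C
Reagents that add atoms: trimethyl(2-methylprop-2-en-1-yl)silane, CC(=C)C[Si](C)(C)C
Why: Hosomi–Sakurai allylation of the bicyclic oxocarbenium ion, in which the silane should attack C9 on the convex face anti to the cyclohexene ring on the neighbouring C10 and so place C8 cis to the C3 side chain across the ring oxygen (2,5-cis-tetrahydrofuran), after which dilute acid hydrolyses the silyl enol ether by protonation at C12 and unveils the C11 ketone without touching C10.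

Step 10
Reactants: 17 (1S,3S,3aR,7R,7aS)-1-[(2S)-2-[(tert-butyldimethylsilyl)oxy]-6-methylhept-5-en-2-yl]-3-(2-methylprop-2-en-1-yl)-7-(prop-1-en-2-yl)hexahydro-2-benzofuran-4(1H)-one
Product: 19 (1S,3S,3aR,4R,7R,7aS)-1-[(2S)-2-[(tert-butyldimethylsilyl)oxy]-6-methylhept-5-en-2-yl]-4-methyl-3-(2-methylprop-2-en-1-yl)-7-(prop-1-en-2-yl)octahydro-2-benzofuran-4-yl butanoate, via bromomagnesium alkoxide 18 (not isolated)
Conditions: MeMgBr, THF, −78 °C; then (PrCO)2O, DMAP, −78 °C → rt
Reagents that add atoms: methylmagnesium bromide, C[Mg]Br; butanoic anhydride, CCCC(=O)OC(=O)CCC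
Why: Grignard addition to the cyclohexanone from the face anti to the axial C10–C9 bond (axial attack on the convex face) should put the new methyl group cis to H10 and the oxygen cis to C9 as C11 requires, and the tertiary magnesium alkoxide is acylated in the flask by the anhydride, which is easier than esterifying the free hindered tertiary alcohol later.

Step 11
Reactants: 19 (1S,3S,3aR,4R,7R,7aS)-1-[(2S)-2-[(tert-butyldimethylsilyl)oxy]-6-methylhept-5-en-2-yl]-4-methyl-3-(2-methylprop-2-en-1-yl)-7-(prop-1-en-2-yl)octahydro-2-benzofuran-4-yl butanoate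
Product: 20 (1S,2S,3S,6Z,9S,10R,11R,14R)-3-[(tert-butyldimethylsilyl)oxy]-2,9-epoxy-3,7,11-trimethyl-14-(prop-1-en-2-yl)bicyclo[8.4.0]tetradec-6-en-11-yl butanoate
Conditions: second-generation Hoveyda–Grubbs catalyst RuCl2(H2IMes)(=CH-C6H4-2-OiPr) (10 mol %), toluene (1 mM), 80 °C
Reagents that add atoms: none
Why: Ring-closing olefin metathesis between the trisubstituted isopropylidene terminus and the 1,1-disubstituted methallyl group, which are held cis on the tetrahydrofuran, should close the nine-membered oxacycle with loss of isobutene, the ring size enforcing the (Z)-C6=C7 geometry and the α-branched isopropenyl group staying a spectator.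

Step 12
Reactants: 20 (1S,2S,3S,6Z,9S,10R,11R,14R)-3-[(tert-butyldimethylsilyl)oxy]-2,9-epoxy-3,7,11-trimethyl-14-(prop-1-en-2-yl)bicyclo[8.4.0]tetradec-6-en-11-yl butanoate
Product: 22 (1S,2S,3S,6Z,9S,10R,11R,14S)-3-[(tert-butyldimethylsilyl)oxy]-2,9-epoxy-14-[(2R)-1-hydroxypropan-2-yl]-3,7,11-trimethylbicyclo[8.4.0]tetradec-6-en-11-yl butanoate, via B-alkyl-9-BBN adduct 21 (not isolated)
Conditions: 9-BBN (9-borabicyclo[3.3.1]nonane), THF, 0 °C → rt; then NaOH (aq.), H2O2, 0 °C
Reagents that add atoms: hydrogen peroxide, OO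
Why: Hydroboration–oxidation in which 9-BBN should react only with the 1,1-disubstituted isopropenyl group and not with the trisubstituted ring olefin, adding to the face turned away from C1 in the rotamer with H14 eclipsing the double bond (minimised A(1,3) strain), which sets C15 (R) and gives the primary alcohol at C16.

Step 13
Reactants: 22 (1S,2S,3S,6Z,9S,10R,11R,14S)-3-[(tert-butyldimethylsilyl)oxy]-2,9-epoxy-14-[(2R)-1-hydroxypropan-2-yl]-3,7,11-trimethylbicyclo[8.4.0]tetradec-6-en-11-yl butanoate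
Product: 23 (2R)-2-[(1S,2S,3S,6Z,9S,10R,11R,14R)-11-(butanoyloxy)-3-[(tert-butyldimethylsilyl)oxy]-2,9-epoxy-3,7,11-trimethylbicyclo[8.4.0]tetradec-6-en-14-yl]propanoic acid
Conditions: TEMPO (cat.), PhI(OAc)2, MeCN/pH 7 buffer, rt
Reagents that add atoms: water, O
Why: Oxoammonium (TEMPO) oxidation in aqueous acetonitrile takes the primary alcohol through the aldehyde hydrate to the carboxylic acid without affecting the olefin, the ester or the silyl ether, and under these near-neutral conditions the α-stereocenter C15 should not epimerise.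

Step 14
Reactants: 23 (2R)-2-[(1S,2S,3S,6Z,9S,10R,11R,14R)-11-(butanoyloxy)-3-[(tert-butyldimethylsilyl)oxy]-2,9-epoxy-3,7,11-trimethylbicyclo[8.4.0]tetradec-6-en-14-yl]propanoic acid
Product: 24 (2R)-2-[(1S,2S,3S,6Z,9S,10R,11R,14R)-11-(butanoyloxy)-2,9-epoxy-3-hydroxy-3,7,11-trimethylbicyclo[8.4.0]tetradec-6-en-14-yl]propanoic acid
Conditions: HF (aq.), MeCN, rt
Reagents that add atoms: none
Why: Fluoride-driven desilylation (Si–F bond formation) of the tertiary silyl ether frees the C3 hydroxyl, while the tertiary butanoate, the olefin and all stereocenters should be unaffected.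

Step 15
Reactants: 24 (2R)-2-[(1S,2S,3S,6Z,9S,10R,11R,14R)-11-(butanoyloxy)-2,9-epoxy-3-hydroxy-3,7,11-trimethylbicyclo[8.4.0]tetradec-6-en-14-yl]propanoic acid
Product: 26 target CNP0294597.2, via mixed anhydride 25 (not isolated)
Conditions: 2,4,6-Cl3C6H2COCl, Et3N, THF, rt; then DMAP, toluene (2 mM), 80 °C
Reagents that add atoms: none
Why: Yamaguchi lactonisation, in which the mixed 2,4,6-trichlorobenzoic anhydride is activated by DMAP and captured at high dilution by the tertiary C3 hydroxyl that the rigid tricycle holds close to C16, should close the seven-membered lactone without forming a stereocenter and without epimerising C15.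

Compound list
1 | nerol, (2Z)-3,7-dimethylocta-2,6-dien-1-ol | OC/C=C(C)\CCC=C(C)C | starting material
2 | (2S,3R)-2,3-epoxynerol, [(2S,3R)-3-methyl-3-(4-methylpent-3-en-1-yl)oxiran-2-yl]methanol | OC[C@@H]1O[C@]1(C)CCC=C(C)C | intermediate
3 | (2R,3R)-3-methyl-3-(4-methylpent-3-en-1-yl)oxirane-2-carbaldehyde (formed and used in the flask) | O=C[C@@H]1O[C@]1(C)CCC=C(C)C | intermediate
4 | (3E)-4-[(2S,3R)-3-methyl-3-(4-methylpent-3-en-1-yl)oxiran-2-yl]but-3-en-2-one | CC(=O)/C=C/[C@@H]1O[C@]1(C)CCC=C(C)C | intermediate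
5 | (3E,5S,6S)-5,6-dihydroxy-6,10-dimethylundeca-3,9-dien-2-one | CC(=O)/C=C/[C@H](O)[C@@](C)(O)CCC=C(C)C | intermediate
6 | Meldrum's acid, 2,2-dimethyl-1,3-dioxane-4,6-dione | CC1(C)OC(=O)CC(=O)O1 | starting material
7 | 3-chloropropanoyl chloride | ClCCC(Cl)=O | starting material
8 | 5-(3-chloro-1-hydroxypropylidene)-2,2-dimethyl-1,3-dioxane-4,6-dione | CC1(C)OC(=O)C(=C(O)CCCl)C(=O)O1 | intermediate
9 | (3E,5S,6S)-6-hydroxy-6,10-dimethyl-2-oxoundeca-3,9-dien-5-yl 5-chloro-3-oxopentanoate | CC(=O)/C=C/[C@H](OC(=O)CC(=O)CCCl)[C@@](C)(O)CCC=C(C)C | intermediate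
10 | (3E,5S,6S)-6-hydroxy-6,10-dimethyl-2-oxoundeca-3,9-dien-5-yl 3-oxopent-4-enoate (Nazarov ester, formed and used in the flask) | CC(=O)/C=C/[C@H](OC(=O)CC(=O)C=C)[C@@](C)(O)CCC=C(C)C | intermediate
11 | (3E,5S,6S)-6-[(tert-butyldimethylsilyl)oxy]-6,10-dimethyl-2-oxoundeca-3,9-dien-5-yl (2Z)-3-[(tert-butyldimethylsilyl)oxy]penta-2,4-dienoate (formed and used in the flask; either enol ether geometry converges) | CC(=O)/C=C/[C@H](OC(=O)/C=C(\O[Si](C)(C)C(C)(C)C)C=C)[C@@](C)(O[Si](C)(C)C(C)(C)C)CCC=C(C)C | intermediate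
12 | (3S,3aS,4R,7aS)-4-acetyl-7-[(tert-butyldimethylsilyl)oxy]-3-[(2S)-2-[(tert-butyldimethylsilyl)oxy]-6-methylhept-5-en-2-yl]-3a,4,5,7a-tetrahydro-2-benzofuran-1(3H)-one | CC(C)(C)[Si](C)(C)OC1=CC[C@@H](C(C)=O)[C@H]2[C@@H]1C(=O)O[C@@H]2[C@@](C)(O[Si](C)(C)C(C)(C)C)CCC=C(C)C | intermediate
13 | (3S,3aS,4R,7aS)-7-[(tert-butyldimethylsilyl)oxy]-3-[(2S)-2-[(tert-butyldimethylsilyl)oxy]-6-methylhept-5-en-2-yl]-4-(prop-1-en-2-yl)-3a,4,5,7a-tetrahydro-2-benzofuran-1(3H)-one | CC(C)(C)[Si](C)(C)OC1=CC[C@@H](C(C)=C)[C@H]2[C@@H]1C(=O)O[C@@H]2[C@@](C)(O[Si](C)(C)C(C)(C)C)CCC=C(C)C | intermediate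
14 | lactol of 13, (3S,3aS,4R,7aS)-configured 1,3,3a,4,5,7a-hexahydro-2-benzofuran-1-ol (aluminium alkoxide in the flask; anomeric mixture, one anomer drawn) | CC(C)(C)[Si](C)(C)OC1=CC[C@@H](C(C)=C)[C@H]2[C@@H]1[C@H](O)O[C@@H]2[C@@](C)(O[Si](C)(C)C(C)(C)C)CCC=C(C)C | intermediate
15 | (3S,3aS,4R,7aS)-7-[(tert-butyldimethylsilyl)oxy]-3-[(2S)-2-[(tert-butyldimethylsilyl)oxy]-6-methylhept-5-en-2-yl]-4-(prop-1-en-2-yl)-1,3,3a,4,5,7a-hexahydro-2-benzofuran-1-yl acetate (anomeric mixture, one anomer drawn) | CC(C)(C)[Si](C)(C)OC1=CC[C@@H](C(C)=C)[C@H]2[C@@H]1[C@H](OC(C)=O)O[C@@H]2[C@@](C)(O[Si](C)(C)C(C)(C)C)CCC=C(C)C | intermediate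
16 | C11 tert-butyldimethylsilyl enol ether (C11=C12) of ketone 17 (formed and used in the flask) | CC(C)(C)[Si](C)(C)OC1=CC[C@@H](C(C)=C)[C@H]2[C@@H]1[C@H](CC(C)=C)O[C@@H]2[C@@](C)(O[Si](C)(C)C(C)(C)C)CCC=C(C)C | intermediate
17 | (1S,3S,3aR,7R,7aS)-1-[(2S)-2-[(tert-butyldimethylsilyl)oxy]-6-methylhept-5-en-2-yl]-3-(2-methylprop-2-en-1-yl)-7-(prop-1-en-2-yl)hexahydro-2-benzofuran-4(1H)-one | O=C1CC[C@@H](C(C)=C)[C@H]2[C@@H]1[C@H](CC(C)=C)O[C@@H]2[C@@](C)(O[Si](C)(C)C(C)(C)C)CCC=C(C)C | intermediate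
18 | bromomagnesium alkoxide of the C11 tertiary alcohol (formed and used in the flask) | Br[Mg]O[C@]1(C)CC[C@@H](C(C)=C)[C@H]2[C@@H]1[C@H](CC(C)=C)O[C@@H]2[C@@](C)(O[Si](C)(C)C(C)(C)C)CCC=C(C)C | intermediate
19 | (1S,3S,3aR,4R,7R,7aS)-1-[(2S)-2-[(tert-butyldimethylsilyl)oxy]-6-methylhept-5-en-2-yl]-4-methyl-3-(2-methylprop-2-en-1-yl)-7-(prop-1-en-2-yl)octahydro-2-benzofuran-4-yl butanoate | CCCC(=O)O[C@]1(C)CC[C@@H](C(C)=C)[C@H]2[C@@H]1[C@H](CC(C)=C)O[C@@H]2[C@@](C)(O[Si](C)(C)C(C)(C)C)CCC=C(C)C | intermediate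
20 | (1S,2S,3S,6Z,9S,10R,11R,14R)-3-[(tert-butyldimethylsilyl)oxy]-2,9-epoxy-3,7,11-trimethyl-14-(prop-1-en-2-yl)bicyclo[8.4.0]tetradec-6-en-11-yl butanoate | CCCC(=O)O[C@]1(C)CC[C@@H](C(C)=C)[C@H]3[C@@H]1[C@@H]1C/C(C)=C\CC[C@](C)(O[Si](C)(C)C(C)(C)C)[C@H]3O1 | intermediate
21 | B-alkyl-9-borabicyclo[3.3.1]nonane adduct of 20 at C16 (formed and used in the flask) | CCCC(=O)O[C@]1(C)CC[C@@H]([C@@H](C)CB4C5CCCC4CCC5)[C@H]3[C@@H]1[C@@H]1C/C(C)=C\CC[C@](C)(O[Si](C)(C)C(C)(C)C)[C@H]3O1 | intermediate
22 | (1S,2S,3S,6Z,9S,10R,11R,14S)-3-[(tert-butyldimethylsilyl)oxy]-2,9-epoxy-14-[(2R)-1-hydroxypropan-2-yl]-3,7,11-trimethylbicyclo[8.4.0]tetradec-6-en-11-yl butanoate | CCCC(=O)O[C@]1(C)CC[C@@H]([C@@H](C)CO)[C@H]3[C@@H]1[C@@H]1C/C(C)=C\CC[C@](C)(O[Si](C)(C)C(C)(C)C)[C@H]3O1 | intermediate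
23 | (2R)-2-[(1S,2S,3S,6Z,9S,10R,11R,14R)-11-(butanoyloxy)-3-[(tert-butyldimethylsilyl)oxy]-2,9-epoxy-3,7,11-trimethylbicyclo[8.4.0]tetradec-6-en-14-yl]propanoic acid | CCCC(=O)O[C@]1(C)CC[C@@H]([C@@H](C)C(=O)O)[C@H]3[C@@H]1[C@@H]1C/C(C)=C\CC[C@](C)(O[Si](C)(C)C(C)(C)C)[C@H]3O1 | intermediate
24 | (2R)-2-[(1S,2S,3S,6Z,9S,10R,11R,14R)-11-(butanoyloxy)-2,9-epoxy-3-hydroxy-3,7,11-trimethylbicyclo[8.4.0]tetradec-6-en-14-yl]propanoic acid | CCCC(=O)O[C@]1(C)CC[C@@H]([C@@H](C)C(=O)O)[C@H]3[C@@H]1[C@@H]1C/C(C)=C\CC[C@](C)(O)[C@H]3O1 | intermediate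
25 | mixed anhydride of acid 24 with 2,4,6-trichlorobenzoic acid (formed and used in the flask) | CCCC(=O)O[C@]1(C)CC[C@@H]([C@@H](C)C(=O)OC(=O)c4c(Cl)cc(Cl)cc4Cl)[C@H]3[C@@H]1[C@@H]1C/C(C)=C\CC[C@](C)(O)[C@H]3O1 | intermediate
26 | CNP0294597.2, the (1S,2S,3S,6Z,9S,10R,11R,14R,15R)-configured 11-butanoate with the C16(=O)–O–C3 lactone | CCCC(=O)O[C@]1(C)CC[C@@H]2[C@H]3[C@@H]1[C@@H]1C/C(C)=C\CC[C@](C)(OC(=O)[C@@H]2C)[C@H]3O1 | target

Total step count: 15. Longest linear sequence: 14 steps (steps 1–3 and 5–15); step 4 prepares the acylating agent 8 from commercial 6 and 7.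

Steps most likely to fail

1. Step 6. The vinyl β-keto ester may undergo amine-induced Michael addition before it is silylated, the methyl ketone of the acceptor may be enol-silylated in competition, or the second ring may close to the trans-fused isomer. The fallback runs the annulation in the anionic manifold, where C10 and C14 are under thermodynamic control, and masks C11 as a ketal instead of a silyl enol ether. Setting out from 9, Cs2CO3 in MeCN (loss of HCl, then base-mediated double Michael addition of Nazarov ester 10) should give the β-keto lactone (3S,3aS,4R,7aS)-4-acetyl-3-[(2S)-2-hydroxy-6-methylhept-5-en-2-yl]hexahydro-2-benzofuran-1,7-dione F1. Excess Ph3P=CH2, which first turns the β-keto lactone into its unreactive enolate, methylenates the methyl ketone to the isopropenyl β-keto lactone F2. Ethane-1,2-diol with HC(OMe)3 and catalytic TsOH gives the C11 dioxolane F3, and TBSOTf/2,6-lutidine gives its tertiary silyl ether F4. iBu2AlH followed by Ac2O/pyridine/DMAP gives the lactol acetate F5, methallylation as in step 9 gives the methallylated ketal F6, and aqueous HCl removes the dioxolane, so the fallback returns at ketone 17.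

2. Step 11. Initiation at the trisubstituted olefin may be slow, so that intermolecular metathesis (oligomers) or engagement of the isopropenyl group competes with closure of the nine-membered ring. The fallback is a two-stage relay in which ring closure no longer depends on the trisubstituted olefin. Setting out from 19, ethenolysis (second-generation Grubbs catalyst RuCl2(PCy3)(H2IMes)(=CHPh), ethylene, CH2Cl2) should exchange the isopropylidene terminus for a vinyl group and give the terminal olefin F7, the hept-6-en-2-yl analogue of 19. Ring-closing metathesis of F7 (monosubstituted plus 1,1-disubstituted olefin, loss of ethene) then returns to the route at 20.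

3. Step 15. Acylation of the tertiary hydroxyl by the activated acid may be slow, which would allow oligomerisation or epimerisation at C15 through a ketene. The fallback closes the ring at the lactol oxidation level instead of by acyl activation. Setting out from 22, aqueous HF in MeCN removes the silyl ether to give the diol F8. nPr4N[RuO4] (cat.) with N-methylmorpholine N-oxide and molecular sieves in CH2Cl2 oxidises the primary alcohol to the hydroxy aldehyde F9, which closes onto the C3 hydroxyl to the seven-membered lactol F10. The same oxidant takes F10 on to the lactone, so the fallback returns at 26.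

Further compounds
F1 | step 6 | (3S,3aS,4R,7aS)-4-acetyl-3-[(2S)-2-hydroxy-6-methylhept-5-en-2-yl]hexahydro-2-benzofuran-1,7-dione | O=C1CC[C@@H](C(C)=O)[C@H]2[C@@H]1C(=O)O[C@@H]2[C@@](C)(O)CCC=C(C)C
F2 | step 6 | (3S,3aS,4R,7aS)-3-[(2S)-2-hydroxy-6-methylhept-5-en-2-yl]-4-(prop-1-en-2-yl)hexahydro-2-benzofuran-1,7-dione | O=C1CC[C@@H](C(C)=C)[C@H]2[C@@H]1C(=O)O[C@@H]2[C@@](C)(O)CCC=C(C)C
F3 | step 6 | C11 ethylene ketal (spiro-1,3-dioxolane) of F2 | O1CCOC12CC[C@@H](C(C)=C)[C@H]3[C@@H]2C(=O)O[C@@H]3[C@@](C)(O)CCC=C(C)C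
F4 | step 6 | tertiary tert-butyldimethylsilyl ether of F3 | O1CCOC12CC[C@@H](C(C)=C)[C@H]3[C@@H]2C(=O)O[C@@H]3[C@@](C)(O[Si](C)(C)C(C)(C)C)CCC=C(C)C
F5 | step 6 | lactol acetate of F4 (anomeric mixture, one anomer drawn) | O1CCOC12CC[C@@H](C(C)=C)[C@H]3[C@@H]2[C@H](OC(C)=O)O[C@@H]3[C@@](C)(O[Si](C)(C)C(C)(C)C)CCC=C(C)C
F6 | step 6 | C11 ethylene ketal of ketone 17 | O1CCOC12CC[C@@H](C(C)=C)[C@H]3[C@@H]2[C@H](CC(C)=C)O[C@@H]3[C@@](C)(O[Si](C)(C)C(C)(C)C)CCC=C(C)C
F7 | step 11 | (1S,3S,3aR,4R,7R,7aS)-1-[(2S)-2-[(tert-butyldimethylsilyl)oxy]hex-5-en-2-yl]-4-methyl-3-(2-methylprop-2-en-1-yl)-7-(prop-1-en-2-yl)octahydro-2-benzofuran-4-yl butanoate | CCCC(=O)O[C@]1(C)CC[C@@H](C(C)=C)[C@H]2[C@@H]1[C@H](CC(C)=C)O[C@@H]2[C@@](C)(O[Si](C)(C)C(C)(C)C)CCC=C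
F8 | step 15 | (1S,2S,3S,6Z,9S,10R,11R,14S)-2,9-epoxy-3-hydroxy-14-[(2R)-1-hydroxypropan-2-yl]-3,7,11-trimethylbicyclo[8.4.0]tetradec-6-en-11-yl butanoate | CCCC(=O)O[C@]1(C)CC[C@@H]([C@@H](C)CO)[C@H]3[C@@H]1[C@@H]1C/C(C)=C\CC[C@](C)(O)[C@H]3O1
F9 | step 15 | C16 aldehyde of F8, 14-[(2R)-1-oxopropan-2-yl] analogue | CCCC(=O)O[C@]1(C)CC[C@@H]([C@@H](C)C=O)[C@H]3[C@@H]1[C@@H]1C/C(C)=C\CC[C@](C)(O)[C@H]3O1
F10 | step 15 | seven-membered C16 lactol of 26 (hemiacetal between C16 and the C3 oxygen, epimeric at C16) | CCCC(=O)O[C@]1(C)CC[C@@H]2[C@H]3[C@@H]1[C@@H]1C/C(C)=C\CC[C@](C)(OC(O)[C@@H]2C)[C@H]3O1
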